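# Proposed synthesis of CNP0116579.1, (2R,3R)-2-(4-hydroxy-3,5-dimethoxyphenyl)-3-methyl-5-methoxy-7-allyl-1,4-benzodioxane (14)

## Analysis of the target

Target 14 is a 1,4-benzodioxane neolignan. Ring A is a benzene ring that carries O1 on C8a, O4 on C4a, a methoxy group on C5 and an allyl group on C7. Ring B is the dioxane ring O1–C2–C3–O4, with ring C (4-hydroxy-3,5-dimethoxyphenyl) on C2 and a methyl group on C3. The two stereocentres C2 and C3 are adjacent and both R, which places aryl and methyl trans on ring B, the more stable arrangement with both groups pseudo-equatorial.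

The sensitive groups are three. The terminal allyl group rules out hydrogenolysis and can move into conjugation under strong base or metal hydride catalysis. The free phenol of ring C lies para to the benzylic ether C2–O1, which can ionise through a quinone methide under forcing acid or base. Both arenes are electron-rich and easily oxidised.

The difficulty is the regiochemistry of ring B on ring A: the oxygen on the methyl-bearing C3 (O4) must sit next to the C5 methoxy group, and a catechol-based route has to tell two very similar phenolic oxygens apart while also fixing both stereocentres absolutely.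

The strategy rests on one feature. C8a, the carbon bonded to O1, is the carbon that carries a methoxy group ortho to the ether oxygen in any ether of 4-allyl-2,6-dimethoxyphenol (1). Ring A can therefore be bought with O4, the C5 methoxy group and the allyl group in place. Ring B is then closed by letting the C2 hydroxyl replace one of the two equivalent methoxy groups, so the regiochemical question does not arise.

## Retrosynthetic reasoning

**14 to 13.** The phenol of ring C is masked as a pivalate. The ester is chosen because it withdraws electron density from ring C (needed in the ring closure), is inert to light and radical-ion conditions, and is removed by mild methanolysis that leaves the allyl group alone.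

**13 to 12.** The O1–C8a bond is cut. This is the only ring B bond whose cleavage returns ring A as an intact 2,6-dimethoxyphenyl ether of 1, with the leaving group (a methoxy group) already on the carbon to be attacked. Cutting C3–O4 or C2–O1 would call for a differentiated catechol and would create a stereocentre during ring closure. Here no bond to C2 or C3 is touched, so both configurations are carried in from the open-chain alcohol 12. The forward reaction must replace an unactivated methoxy group on an electron-rich ring by a secondary alcohol. This is impossible thermally and is attempted by one-electron oxidation of ring A to its radical cation under acridinium photocatalysis.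

**12 to 10.** The pivalate is exchanged for a silyl ether. The silyl ether is what the organolithium chemistry further back tolerates; the pivalate is what the ring closure needs. The exchange passes through free phenol 11.

**10 to 9.** The carbinol stereocentre C1 (the future C2) is taken back to ketone 9. The reduction must give the threo (1R,2R) alcohol by 1,2-induction from the existing aryloxy-bearing centre, which calls for a bulky hydride under non-chelating, Felkin–Anh conditions.

**9 to 4 and 6.** The aryl–carbonyl bond is cut. Weinreb amide 4 and aryl-lithium 7 (from bromide 6, itself from bromophenol 5) join through the stable tetrahedral adduct 8. This avoids double addition and keeps the epimerisable α-aryloxy ketone from forming until the quench.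

**4 to 3, and 3 to 1 and 2.** The C3–O4 ether bond is cut. The methyl-bearing stereocentre comes from the chiral pool: lactate ester 2 brings the methyl group, the oxidation level for the later C–C bond formation and the (S) configuration, which a Mitsunobu reaction with phenol 1 inverts to the required (R) ether 3. Amide 4 follows by ester aminolysis.

## Alternatives that were turned down

**Alternative 1:** C3–O4 and C2–C3 are cut together, so that a ring A phenol, a two-carbon diazo ester and a ring C aldehyde are joined in one step.
- **Forward key step:** Rh2(OAc)4 turns ethyl diazoacetate A1 into a rhodium carbene. Bromophenol 5 (serving here as ring A) adds to give a protic oxonium ylide. This enol equivalent is trapped by 4-formyl-2,6-dimethoxyphenyl pivalate A2 under a chiral phosphoric acid, giving the α-aryloxy-β-hydroxy ester A3.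
- **For:** it is convergent, uses three simple components, forms a C–O and a C–C bond at once, and sets the aryloxy-bearing centre catalytically.
- **Against:**
  - A3 carries an ethyl ester where the target has the C3 methyl group. Reduction, activation and hydride displacement are needed, with an aryl pivalate and a free benzylic alcohol in the way.
  - The bromine must still be exchanged for allyl by cross-coupling.
  - The carbinol configuration is not secured. Ylides from hindered phenols tend to collapse by 1,2-proton shift to plain O–H insertion products before an aldehyde can intercept them.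
  - Ring B is still open after the key step, so the O1–C8a bond has to be made by the same methoxy substitution anyway.
- **Comparison:** it is stronger in convergence and in catalytic C–C bond formation. The chosen route takes the methyl group and the C3 configuration from 2, needs no correction of oxidation level, and reaches the same ring closure in fewer steps.

**Alternative 2:** ring A is built, not bought. O4–C4a and O1–C2 are cut, leading back to ethyl 4-diazo-3,5-dioxocyclohexane-1-carboxylate A4 and the ring C epoxide A5, 2,6-dimethoxy-4-[(2R,3R)-3-methyloxiran-2-yl]phenyl pivalate.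
- **Forward key step:** Rh2(OAc)4 converts A4 into a carbene, the epoxide oxygen of A5 adds to give an oxonium ylide, the benzylic C–O bond opens and the enolate oxygen closes on C2. The product is the dioxene-fused cyclohexenone A6 with ring B complete.
- **For:** both ring B C–O bonds form in one precedented type of ring expansion. The mechanism fixes which oxygen goes to which carbon, C3 keeps the configuration of A5, and the symmetric dione raises no regiochemical question.
- **Against:**
  - Ring A arrives at the wrong oxidation level and with the wrong substituents. The C5 ketone must be dehydrogenated to a phenol and methylated, and the C7 ester must be homologated to an allyl group. This is about six further steps, several of them reductions that threaten the pivalate.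
  - The benzylic opening is cation-like, so the C2 configuration rests on a thermodynamic preference for trans and not on stereospecificity. A clean inversion at C2 would give the cis isomer from A5.
  - A5 needs its own asymmetric epoxidation.
- **Comparison:** it is stronger in how ring B is made. It is much weaker in step economy, and the chosen strategy keeps ring A exactly as it is sold in 1.

**Alternative 3:** C3–O4 and a C–H bond of the methyl group are cut, so that the methyl group and ring B both arise from a vinyl group.
- **Substrate:** the branched allylic aryl ether A7, 4-[(1S)-1-(5-bromo-2-hydroxy-3-methoxyphenoxy)prop-2-en-1-yl]-2,6-dimethoxyphenyl pivalate.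
- **Forward key step:** Co(salen), a silane and an N-fluoropyridinium oxidant transfer a hydrogen atom to the terminal alkene carbon. The C3 radical is oxidised and captured by the ring A phenol O4, giving the bromo-benzodioxane A8.
- **For:** cobalt-catalysed hydroalkoxylation of alkenyl phenols is a known reaction type. A7 is within reach of an asymmetric allylic etherification that sets C2.
- **Against:**
  - C3 is created during ring closure, so the trans/cis outcome depends only on induction from C2 through a cationic or organocobalt intermediate.
  - The C3 radical is β to an aryloxy group and next to the aryl-bearing carbon, so loss of an aryloxyl radical and 1,2-aryl shift compete.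
  - The allyl group cannot be present, because its alkene would undergo the same hydrogen atom transfer. Ring A must carry bromine, and the allyl group comes by a late cross-coupling.
  - The ring A partner is a catechol whose two hydroxyls must be told apart by protection.
- **Comparison:** on precedent this alternative is stronger than the chosen strategy, and its length is similar. The chosen strategy offers both stereocentres fixed before the ring closes, the allyl group present from the first step, and no catechol differentiation.

Key step: step 7

Assumption: 1, 2 and 5 are bought, and the acridinium photocatalyst is used as its 3,6-di-tert-butyl tetrafluoroborate salt, the member of the 9-mesityl-10-phenylacridinium family that best resists nucleophilic bleaching.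

## Route

**Step 1**
Reactants: 1 4-allyl-2,6-dimethoxyphenol; 2 ethyl (S)-lactate
Product: 3 ethyl (2R)-2-(4-allyl-2,6-dimethoxyphenoxy)propanoate
Conditions: PPh3, DIAD, THF, 0 → 25 °C
Reagents that add atoms: none
Why: Mitsunobu etherification; the phenoxide displaces the oxyphosphonium group of the lactate in an SN2 step, so the (S) carbinol centre is inverted to the (R) aryl ether. α-Hydroxy esters are good substrates because the adjacent ester suppresses ionisation.

**Step 2**
Reactants: 3 ethyl (2R)-2-(4-allyl-2,6-dimethoxyphenoxy)propanoate
Product: 4 (2R)-2-(4-allyl-2,6-dimethoxyphenoxy)-N-methoxy-N-methylpropanamide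
Conditions: MeNH(OMe)·HCl, iPrMgCl, THF, −20 → 0 °C
Reagents that add atoms: N,O-dimethylhydroxylamine hydrochloride, CNOC.Cl
Why: Weinreb amide formation by aminolysis of the ester with the chloromagnesium amide made in the flask. The amide base is weak and the reaction runs below 0 °C, so the α-aryloxy stereocentre should be kept.

**Step 3**
Reactants: 5 4-bromo-2,6-dimethoxyphenol
Product: 6 (4-bromo-2,6-dimethoxyphenoxy)(tert-butyl)dimethylsilane
Conditions: TBSCl, imidazole, DMF, 25 °C
Reagents that add atoms: tert-butyldimethylsilyl chloride, CC(C)(C)[Si](C)(C)Cl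
Why: Imidazole-promoted silylation of a phenol. The silyl ether masks the acidic hydroxyl for the halogen–lithium exchange and, being para to bromine, cannot undergo anionic silyl migration.

**Step 4**
Reactants: 6 (4-bromo-2,6-dimethoxyphenoxy)(tert-butyl)dimethylsilane; 4 (2R)-2-(4-allyl-2,6-dimethoxyphenoxy)-N-methoxy-N-methylpropanamide
Product: 9 (2R)-2-(4-allyl-2,6-dimethoxyphenoxy)-1-[4-(tert-butyldimethylsilyloxy)-3,5-dimethoxyphenyl]propan-1-one, via aryl-lithium 7 (not isolated), via lithium hemiaminal alkoxide 8 (not isolated)
Conditions: 6, n-BuLi, THF, −78 °C; then 4, −78 °C; cold aq NH4Cl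
Reagents that add atoms: none
Why: Bromine–lithium exchange followed by Weinreb ketone synthesis. The chelated tetrahedral adduct 8 persists at −78 °C, which prevents double addition and keeps the ketone with its acidic α-hydrogen from forming until the buffered quench, so C2 should not epimerise.

**Step 5**
Reactants: 9 (2R)-2-(4-allyl-2,6-dimethoxyphenoxy)-1-[4-(tert-butyldimethylsilyloxy)-3,5-dimethoxyphenyl]propan-1-one
Product: 10 (1R,2R)-2-(4-allyl-2,6-dimethoxyphenoxy)-1-[4-(tert-butyldimethylsilyloxy)-3,5-dimethoxyphenyl]propan-1-ol
Conditions: KBH(s-Bu)3, THF, −78 → −40 °C; aq NH4Cl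
Reagents that add atoms: none
Why: Diastereoselective ketone reduction under polar Felkin–Anh control: the C–OAr bond at C2 lies anti to the incoming bulky hydride, which passes the small hydrogen, so the new C1 centre should be R and the alcohol threo (1R,2R). The large, weakly coordinating potassium ion is chosen so that chelation, which would lead to the erythro alcohol, does not compete.

**Step 6**
Reactants: 10 (1R,2R)-2-(4-allyl-2,6-dimethoxyphenoxy)-1-[4-(tert-butyldimethylsilyloxy)-3,5-dimethoxyphenyl]propan-1-ol
Product: 12 4-[(1R,2R)-2-(4-allyl-2,6-dimethoxyphenoxy)-1-hydroxypropyl]-2,6-dimethoxyphenyl pivalate, via free phenol 11 (not isolated)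
Conditions: Bu4NF (1.05 equiv), THF, 0 °C; then PivCl (1.1 equiv), 0 °C
Reagents that add atoms: pivaloyl chloride, CC(C)(C)C(=O)Cl
Why: Fluoride cleavage of the aryl silyl ether gives 11 as its tetrabutylammonium phenoxide. This is far more nucleophilic than the neutral secondary benzylic alcohol and should be acylated selectively by the hindered acid chloride without an acyl-transfer catalyst (chemoselective O-acylation of a phenoxide).

**Step 7**
Reactants: 12 4-[(1R,2R)-2-(4-allyl-2,6-dimethoxyphenoxy)-1-hydroxypropyl]-2,6-dimethoxyphenyl pivalate
Product: 13 4-[(2R,3R)-7-allyl-5-methoxy-3-methyl-2,3-dihydro-1,4-benzodioxin-2-yl]-2,6-dimethoxyphenyl pivalate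
Conditions: 3,6-di-tert-butyl-9-mesityl-10-phenylacridinium tetrafluoroborate (5 mol %), ClCH2CH2Cl/CF3CH2OH 4:1 (0.02 M), 455 nm LEDs, N2, 25 °C
Reagents that add atoms: none
Why: Proposed new method: the excited acridinium, a strong one-electron oxidant, should oxidise 12 to an arene radical cation whose hole settles on ring A, the ring without an acyloxy group; there the tethered oxygen on C4a is twisted out of conjugation by its two ortho neighbours, so the singly occupied orbital is that of a 1,3-dimethoxybenzene, with large coefficients on the two methoxy-bearing carbons and a node through C4a and the allyl-bearing carbon. The C2 hydroxyl adds ipso to one of these carbons (the future C8a), proton loss gives a 1-alkoxy-1-methoxycyclohexadienyl radical, the acridinyl radical returns the electron, and loss of methanol rearomatises the ring, so the step is redox-neutral and needs only light and catalyst. The closest known reaction type is the acridinium-photocatalysed cation-radical-accelerated nucleophilic aromatic substitution of methoxyarenes by nitrogen and oxygen nucleophiles; what is new is the intramolecular use of a secondary benzylic alcohol on a 1,2,3-trioxygenated ring. Ring B closes in a six-membered exo-type mode (ring atoms O1, C2, C3, O4, C4a, C8a; the attacked C8a=C8 π bond stays outside the new ring), and no stereocentre is formed, since no bond to C2 or C3 is broken and both configurations are carried over from 12. The step needs three selectivities: ring A over ring C, which the electron-withdrawing pivalate should secure; attack at a methoxy-bearing carbon and not at C4a, which the tether can also reach through a five-membered spiro adduct that would open an aryl shift of the Smiles type from one oxygen to the other, a path disfavoured by the orbital node at C4a and reversible; and a choice between the two methoxy carbons, which are equivalent by the local symmetry of ring A. The allyl alkene lies well above the oxidation potential reached, and its CH2 group sits on the nodal carbon, which should slow benzylic deprotonation of the radical cation.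

**Step 8**
Reactants: 13 4-[(2R,3R)-7-allyl-5-methoxy-3-methyl-2,3-dihydro-1,4-benzodioxin-2-yl]-2,6-dimethoxyphenyl pivalate
Product: 14 4-[(2R,3R)-7-allyl-5-methoxy-3-methyl-2,3-dihydro-1,4-benzodioxin-2-yl]-2,6-dimethoxyphenol
Conditions: K2CO3 (cat.), MeOH, 25 °C; aq NH4Cl
Reagents that add atoms: none
Why: Base-catalysed methanolysis of an aryl ester. The phenoxide is a good leaving group, so the pivalate should be cleaved at room temperature while the allyl group, the ethers and both stereocentres stay untouched.

## Compound list

1 | 4-allyl-2,6-dimethoxyphenol | C=CCc1cc(OC)c(O)c(OC)c1 | starting material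
2 | ethyl (S)-lactate | C[C@H](O)C(=O)OCC | starting material
3 | ethyl (2R)-2-(4-allyl-2,6-dimethoxyphenoxy)propanoate | C=CCc1cc(OC)c(O[C@H](C)C(=O)OCC)c(OC)c1 | intermediate
4 | (2R)-2-(4-allyl-2,6-dimethoxyphenoxy)-N-methoxy-N-methylpropanamide | C=CCc1cc(OC)c(O[C@H](C)C(=O)N(C)OC)c(OC)c1 | intermediate
5 | 4-bromo-2,6-dimethoxyphenol | COc1cc(Br)cc(OC)c1O | starting material
6 | (4-bromo-2,6-dimethoxyphenoxy)(tert-butyl)dimethylsilane | COc1cc(Br)cc(OC)c1O[Si](C)(C)C(C)(C)C | intermediate
7 | [4-(tert-butyldimethylsilyloxy)-3,5-dimethoxyphenyl]lithium | [Li]c1cc(OC)c(O[Si](C)(C)C(C)(C)C)c(OC)c1 | intermediate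
8 | lithium (2R)-2-(4-allyl-2,6-dimethoxyphenoxy)-1-[4-(tert-butyldimethylsilyloxy)-3,5-dimethoxyphenyl]-1-[methoxy(methyl)amino]propan-1-olate (tetrahedral adduct, C1 undefined) | C=CCc1cc(OC)c(O[C@H](C)C(O[Li])(N(C)OC)c2cc(OC)c(O[Si](C)(C)C(C)(C)C)c(OC)c2)c(OC)c1 | intermediate
9 | (2R)-2-(4-allyl-2,6-dimethoxyphenoxy)-1-[4-(tert-butyldimethylsilyloxy)-3,5-dimethoxyphenyl]propan-1-one | C=CCc1cc(OC)c(O[C@H](C)C(=O)c2cc(OC)c(O[Si](C)(C)C(C)(C)C)c(OC)c2)c(OC)c1 | intermediate
10 | (1R,2R)-2-(4-allyl-2,6-dimethoxyphenoxy)-1-[4-(tert-butyldimethylsilyloxy)-3,5-dimethoxyphenyl]propan-1-ol | C=CCc1cc(OC)c(O[C@H](C)[C@H](O)c2cc(OC)c(O[Si](C)(C)C(C)(C)C)c(OC)c2)c(OC)c1 | intermediate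
11 | 4-[(1R,2R)-2-(4-allyl-2,6-dimethoxyphenoxy)-1-hydroxypropyl]-2,6-dimethoxyphenol (present as its tetrabutylammonium phenoxide) | C=CCc1cc(OC)c(O[C@H](C)[C@H](O)c2cc(OC)c(O)c(OC)c2)c(OC)c1 | intermediate
12 | 4-[(1R,2R)-2-(4-allyl-2,6-dimethoxyphenoxy)-1-hydroxypropyl]-2,6-dimethoxyphenyl pivalate | C=CCc1cc(OC)c(O[C@H](C)[C@H](O)c2cc(OC)c(OC(=O)C(C)(C)C)c(OC)c2)c(OC)c1 | intermediate
13 | 4-[(2R,3R)-7-allyl-5-methoxy-3-methyl-2,3-dihydro-1,4-benzodioxin-2-yl]-2,6-dimethoxyphenyl pivalate | C=CCc1cc(OC)c2c(c1)O[C@H](c1cc(OC)c(OC(=O)C(C)(C)C)c(OC)c1)[C@@H](C)O2 | intermediate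
14 | 4-[(2R,3R)-7-allyl-5-methoxy-3-methyl-2,3-dihydro-1,4-benzodioxin-2-yl]-2,6-dimethoxyphenol | C=CCc1cc(OC)c2c(c1)O[C@H](c1cc(OC)c(O)c(OC)c1)[C@@H](C)O2 | target

## Step count and least certain steps

Total step count: 8. Longest linear sequence: 7 steps (steps 1, 2, 4, 5, 6, 7 and 8, from 1 and 2); step 3 is a one-step side branch.

**Step 7 (key step, proposed new method).**
What may go wrong:
- Spiro attack of the hydroxyl at C4a followed by oxygen-to-oxygen aryl migration, which would lead on to ring closure with the methoxy group next to O1 instead of O4.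
- Residence of the hole on ring C, leading to loss of the benzylic hydrogen or cleavage of the C1–C2 bond, as is typical of β-aryloxy benzylic alcohol radical cations.
- Trapping of the hole by the product, whose ring A has both ring oxygens held in conjugation and is easier to oxidise than 12. This could stall the reaction or exchange the remaining methoxy group with the fluorinated alcohol.
- Migration of the allyl double bond after benzylic deprotonation.

A more strongly withdrawing acyl or sulfonyl group on ring C is a tuning option inside the step.

Fallback with known chemistry (the leaving group becomes bromide and the bond is made by palladium catalysis). It sets out from 2 and 6 and returns at 14.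
- Mitsunobu reaction of 2 with 4-allyl-2-bromo-6-methoxyphenol F1 gives ethyl (2R)-2-(4-allyl-2-bromo-6-methoxyphenoxy)propanoate F2.
- Aminolysis as in step 2 gives (2R)-2-(4-allyl-2-bromo-6-methoxyphenoxy)-N-methoxy-N-methylpropanamide F3.
- Bromide 6 is converted with magnesium turnings into [4-(tert-butyldimethylsilyloxy)-3,5-dimethoxyphenyl]magnesium bromide F4. The Grignard reagent is used so that no halogen–metal exchange with the ring A bromide intervenes. Addition to F3 gives (2R)-2-(4-allyl-2-bromo-6-methoxyphenoxy)-1-[4-(tert-butyldimethylsilyloxy)-3,5-dimethoxyphenyl]propan-1-one F5.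
- Reduction with KBH(s-Bu)3 as in step 5 gives (1R,2R)-2-(4-allyl-2-bromo-6-methoxyphenoxy)-1-[4-(tert-butyldimethylsilyloxy)-3,5-dimethoxyphenyl]propan-1-ol F6.
- Intramolecular C–O coupling closes ring B at the brominated carbon with retention at C2. Conditions: Pd(OAc)2 as source of zerovalent palladium, 2-(di-tert-butylphosphino)-1,1'-binaphthyl, Cs2CO3, toluene, 70 °C. The product is tert-butyl{4-[(2R,3R)-7-allyl-5-methoxy-3-methyl-2,3-dihydro-1,4-benzodioxin-2-yl]-2,6-dimethoxyphenoxy}dimethylsilane F7.
- Bu4NF in THF then gives 14.

**Step 5.**
What may go wrong: poor facial selectivity. The oxygen-rich aryloxy group (ether oxygen flanked by two methoxy groups) may hold the counter-ion in a chelate with the carbonyl oxygen, which steers hydride to the opposite face and erodes the threo preference.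

Fallback (chelation is used on purpose and C1 is then inverted). It sets out from 9 and returns at 11.
- Zn(BH4)2 in Et2O at 0 °C should give (1S,2R)-2-(4-allyl-2,6-dimethoxyphenoxy)-1-[4-(tert-butyldimethylsilyloxy)-3,5-dimethoxyphenyl]propan-1-ol F8.
- Mitsunobu reaction with 4-nitrobenzoic acid (PPh3, DIAD) inverts C1 and gives (1R,2R)-2-(4-allyl-2,6-dimethoxyphenoxy)-1-[4-(tert-butyldimethylsilyloxy)-3,5-dimethoxyphenyl]propyl 4-nitrobenzoate F9.
- K2CO3 in MeOH removes both the ester and the aryl silyl ether to give phenol 11, which is pivaloylated (PivCl, Et3N, CH2Cl2, 0 °C) to 12.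

**Step 1.**
What may go wrong: slow coupling of the di-ortho-substituted phenol, so that alkylation of the reduced azodicarboxylate or elimination of the activated lactate to the acrylate takes over.

Fallback (SN2 alkylation in place of redox condensation). It sets out from 2 and returns at 3.
- Tf2O and 2,6-lutidine in CH2Cl2 at −78 °C convert 2 into ethyl (2S)-2-(trifluoromethylsulfonyloxy)propanoate F10.
- The phenoxide of 1 (K2CO3, MeCN, 0 °C) displaces the triflate with inversion to give 3.

**Step 6.**
What may go wrong: acylation of the benzylic hydroxyl as well, or loss of hydroxide from the para-phenoxide benzylic alcohol through a quinone methide while the phenoxide is free.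

Fallback (the order of events is changed so that no free alcohol is present during acylation). It sets out from 9 and returns at 12.
- Buffered desilylation (Bu4NF, AcOH, THF, 0 °C) gives (2R)-2-(4-allyl-2,6-dimethoxyphenoxy)-1-(4-hydroxy-3,5-dimethoxyphenyl)propan-1-one F11.
- PivCl and Et3N in CH2Cl2 give 4-[(2R)-2-(4-allyl-2,6-dimethoxyphenoxy)propanoyl]-2,6-dimethoxyphenyl pivalate F12.
- Reduction with KBH(s-Bu)3 at −78 °C as in step 5 gives 12 directly.

## Further compounds

F1 | step 7 | 4-allyl-2-bromo-6-methoxyphenol | C=CCc1cc(Br)c(O)c(OC)c1
F2 | step 7 | ethyl (2R)-2-(4-allyl-2-bromo-6-methoxyphenoxy)propanoate | C=CCc1cc(Br)c(O[C@H](C)C(=O)OCC)c(OC)c1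
F3 | step 7 | (2R)-2-(4-allyl-2-bromo-6-methoxyphenoxy)-N-methoxy-N-methylpropanamide | C=CCc1cc(Br)c(O[C@H](C)C(=O)N(C)OC)c(OC)c1
F4 | step 7 | [4-(tert-butyldimethylsilyloxy)-3,5-dimethoxyphenyl]magnesium bromide | Br[Mg]c1cc(OC)c(O[Si](C)(C)C(C)(C)C)c(OC)c1
F5 | step 7 | (2R)-2-(4-allyl-2-bromo-6-methoxyphenoxy)-1-[4-(tert-butyldimethylsilyloxy)-3,5-dimethoxyphenyl]propan-1-one | C=CCc1cc(Br)c(O[C@H](C)C(=O)c2cc(OC)c(O[Si](C)(C)C(C)(C)C)c(OC)c2)c(OC)c1
F6 | step 7 | (1R,2R)-2-(4-allyl-2-bromo-6-methoxyphenoxy)-1-[4-(tert-butyldimethylsilyloxy)-3,5-dimethoxyphenyl]propan-1-ol | C=CCc1cc(Br)c(O[C@H](C)[C@H](O)c2cc(OC)c(O[Si](C)(C)C(C)(C)C)c(OC)c2)c(OC)c1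
F7 | step 7 | tert-butyl{4-[(2R,3R)-7-allyl-5-methoxy-3-methyl-2,3-dihydro-1,4-benzodioxin-2-yl]-2,6-dimethoxyphenoxy}dimethylsilane | C=CCc1cc(OC)c2c(c1)O[C@H](c1cc(OC)c(O[Si](C)(C)C(C)(C)C)c(OC)c1)[C@@H](C)O2
F8 | step 5 | (1S,2R)-2-(4-allyl-2,6-dimethoxyphenoxy)-1-[4-(tert-butyldimethylsilyloxy)-3,5-dimethoxyphenyl]propan-1-ol | C=CCc1cc(OC)c(O[C@H](C)[C@@H](O)c2cc(OC)c(O[Si](C)(C)C(C)(C)C)c(OC)c2)c(OC)c1
F9 | step 5 | (1R,2R)-2-(4-allyl-2,6-dimethoxyphenoxy)-1-[4-(tert-butyldimethylsilyloxy)-3,5-dimethoxyphenyl]propyl 4-nitrobenzoate | C=CCc1cc(OC)c(O[C@H](C)[C@H](OC(=O)c2ccc(cc2)[N+](=O)[O-])c2cc(OC)c(O[Si](C)(C)C(C)(C)C)c(OC)c2)c(OC)c1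
F10 | step 1 | ethyl (2S)-2-(trifluoromethylsulfonyloxy)propanoate | CCOC(=O)[C@H](C)OS(=O)(=O)C(F)(F)F
F11 | step 6 | (2R)-2-(4-allyl-2,6-dimethoxyphenoxy)-1-(4-hydroxy-3,5-dimethoxyphenyl)propan-1-one | C=CCc1cc(OC)c(O[C@H](C)C(=O)c2cc(OC)c(O)c(OC)c2)c(OC)c1
F12 | step 6 | 4-[(2R)-2-(4-allyl-2,6-dimethoxyphenoxy)propanoyl]-2,6-dimethoxyphenyl pivalate | C=CCc1cc(OC)c(O[C@H](C)C(=O)c2cc(OC)c(OC(=O)C(C)(C)C)c(OC)c2)c(OC)c1
A1 | alternative 1 | ethyl diazoacetate | CCOC(=O)C=[N+]=[N-]
A2 | alternative 1 | 4-formyl-2,6-dimethoxyphenyl pivalate | COc1cc(C=O)cc(OC)c1OC(=O)C(C)(C)C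
A3 | alternative 1 | ethyl (2S)-2-(4-bromo-2,6-dimethoxyphenoxy)-3-(3,5-dimethoxy-4-pivaloyloxyphenyl)-3-hydroxypropanoate (either carbinol epimer) | COc1cc(Br)cc(OC)c1O[C@H](C(=O)OCC)C(O)c1cc(OC)c(OC(=O)C(C)(C)C)c(OC)c1
A4 | alternative 2 | ethyl 4-diazo-3,5-dioxocyclohexane-1-carboxylate | CCOC(=O)C1CC(=O)C(=[N+]=[N-])C(=O)C1
A5 | alternative 2 | 2,6-dimethoxy-4-[(2R,3R)-3-methyloxiran-2-yl]phenyl pivalate | C[C@H]1O[C@@H]1c1cc(OC)c(OC(=O)C(C)(C)C)c(OC)c1
A6 | alternative 2 | ethyl (2R,3R)-2-(3,5-dimethoxy-4-pivaloyloxyphenyl)-3-methyl-5-oxo-2,3,5,6,7,8-hexahydro-1,4-benzodioxine-7-carboxylate (C7 epimers) | CCOC(=O)C1CC(=O)C2=C(C1)O[C@H](c1cc(OC)c(OC(=O)C(C)(C)C)c(OC)c1)[C@@H](C)O2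
A7 | alternative 3 | 4-[(1S)-1-(5-bromo-2-hydroxy-3-methoxyphenoxy)prop-2-en-1-yl]-2,6-dimethoxyphenyl pivalate | C=C[C@H](Oc1cc(Br)cc(OC)c1O)c1cc(OC)c(OC(=O)C(C)(C)C)c(OC)c1
A8 | alternative 3 | 4-[(2R,3R)-7-bromo-5-methoxy-3-methyl-2,3-dihydro-1,4-benzodioxin-2-yl]-2,6-dimethoxyphenyl pivalate | COc1cc(Br)cc2O[C@H](c3cc(OC)c(OC(=O)C(C)(C)C)c(OC)c3)[C@@H](C)Oc12
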